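Start from 12.9%: that is the target the north-east run shows at 4.00 min, as a share of its 0.17 M substrate. The north-west run, with 0.38 M charged, shows 5.3% at the same time. These two shares are of different charges, so multiply each reading by its charge and divide by the time.

| flask | substrate | coupling partner | initiator | remark | time |
|---|---|---|---|---|---|
| north-east | 0.17 M | 0.221 M | 1.7 mM | run made earlier |  |
| north-west | 0.38 M | 0.221 M | 1.7 mM | run made earlier |  |
| Friday's | 0.12 M | 0.221 M | 1.7 mM |  | 8.0 min |
| Thursday's | 0.15 M | 0.221 M | 1.7 mM |  | 8.0 min |
| Wednesday's | 0.25 M | 0.221 M | 1.7 mM |  | 8.0 min |

| run | time / min | target / % |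
|---|---|---|
| north-east | 1.00 | 3.2 |
| north-east | 2.00 | 6.4 |
| north-east | 3.00 | 9.1 |
| north-east | 4.00 | 12.9 |
| north-west | 0.500 | 0.5 |
| north-west | 1.33 | 2.3 |
| north-west | 2.50 | 3.6 |
| north-west | 4.00 | 5.3 |

(standard deviation of a reading: 0.3 percentage points)

- "hardly changes" means that all values lie within two and a half points (for a concentration: within two and a half percent of the largest)

- [target] at the end for Friday's, Thursday's, Wednesday's, in this order
- how that number moves from the first to the last of them (rises all the way / falls, then rises / rises, then falls / falls all the way / hardly changes)

North-east then makes 0.00548 M/min and north-west 0.00503 M/min. Both runs climb in nearly straight lines, so take the mean of the two, 0.00526 M/min, and call this molar amount of target made per minute the absolute rate.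

Turn the substrate first. By hand, a rate that followed the charge would grow 2.24-fold from north-east to north-west, and the percentages would stay equal. Instead, the north-west rate is 0.918 of the north-east rate, with each reading scattered by 0.3 percentage points. Read this as zero order in substrate, so expect the same molar amount from each of the asked charges, and a percentage that falls as the charge grows.

Turn the time next. A straight line gives rate times time, so 8.0 min gives 0.0421 M. Check that against the other end: this is 35.1% of the 0.12 M substrate in Friday's flask, so that charge has room for it. Coupling partner and initiator are not turned here, at 0.221 M and 1.7 mM, so these readings say nothing of them. Commit to 0.0421 M for each flask, with a flat row.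

The forecast gives the same: 0.042 M, 0.042 M and 0.042 M, with the shape hardly changes, on the ground that “more than doubling the substrate changes nothing”.

The flask gives 0.0353 M, 0.0353 M and 0.0353 M, and the shape is: hardly changes.

    initiator → 2 initiating radical (k = 1.80 × 10⁻⁴ /min)
    substrate + initiating radical → capped initiator + first chain carrier (k = 2.60 × 10⁷ /M/s)
    coupling partner + first chain carrier → target + second chain carrier (k = 1.60 × 10⁵ /M/s)
    substrate + second chain carrier → by-product + first chain carrier (k = 6.00 × 10⁵ /M/s)
    2 first chain carrier → ended chains (k = 6.90 × 10⁸ /M/s)
    coupling partner → decomposed reagent (k = 0.0360 /min)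
    substrate → decomposition product (k = 8.20 × 10⁻⁵ /min)
    coupling partner ⇌ dormant form (K = 0.710, k = 0.00850 /min)

At 8.00 min, Friday's flask holds 57.1% of its coupling partner. Use the absolute rate once more: over 4.00 min it gives 0.0210 M, and Friday's flask has made 0.0201 M by then. Over the following 4.00 min, though, Friday's flask makes on average 0.00381 M/min, less than 0.00526 M/min. Wednesday's flask averages 0.00441 M/min over its 8.0 min, which is 0.839 of the absolute rate.

The readings were computed for substances that don't exist, noise included.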